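**Retrosynthetic overview**
1. The target acid comes from one global hydrogenolysis of a tribenzyl precursor (two aryl benzyl ethers and one benzyl ester).
2. The key disconnection is the flavone C6–CH(Ph) bond. The cinnamate β-carbon, normally an acceptor, is used as a nucleophile (an enantioenriched β-trifluoroborato ester, a boron homoenolate). It is joined with inversion to the C–I carbon of a 6-iodoflavone.
3. The boron homoenolate comes from benzyl cinnamate by copper-catalysed asymmetric conjugate borylation. This step creates the stereocentre and the coupling transfers it.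
4. The 6-iodoflavone comes from apigenin by 7,4'-dibenzylation, then iodination directed by the free 5-OH.
5. Ring order: no ring is formed. Rings A, C and B arrive intact in apigenin, and the phenyl ring arrives in the cinnamate.

Assumption: the stereocentre in the SMILES reads as (R) (flavone C6 > phenyl > CH2CO2H > H), and the commercial antipode of the ferrocenyl diphosphine that gives the (S)-boronate is used, its sense checked once by oxidising a sample to the known β-hydroxy ester.

**Route**

Step 1
Reactants: 1 apigenin (5,7,4'-trihydroxyflavone)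
Product: 2 7,4'-di-O-benzylapigenin, 7-(benzyloxy)-2-[4-(benzyloxy)phenyl]-5-hydroxy-4H-chromen-4-one
Conditions: BnBr (2.2 equiv), K2CO3 (2.5 equiv), DMF, rt to 50 °C
Reagents that add atoms: benzyl bromide, BrCc1ccccc1
Why: Williamson etherification, in which the two acidic phenols (7 and 4') are benzylated while the 5-OH, hydrogen-bonded to the C4 carbonyl, stays free.

Step 2
Reactants: 2 7,4'-di-O-benzylapigenin
Product: 3 6-iodo-7,4'-di-O-benzylapigenin, 7-(benzyloxy)-2-[4-(benzyloxy)phenyl]-5-hydroxy-6-iodo-4H-chromen-4-one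
Conditions: NIS (1.05 equiv), DMF, rt, dark
Reagents that add atoms: N-iodosuccinimide, O=C1CCC(=O)N1I
Why: Electrophilic aromatic iodination under neutral conditions goes ortho to the free chelated 5-OH, which is the established C6 selectivity of 5-hydroxy-7-alkoxyflavones, so C8, C3 and ring B are left alone.

Step 3
Reactants: 4 benzyl (E)-cinnamate
Product: 6 potassium (S)-[3-(benzyloxy)-3-oxo-1-phenylpropyl]trifluoroborate, via pinacol boronate 5 (not isolated)
Conditions: CuCl (3 mol%), NaOtBu (6 mol%), 1-[2-(diphenylphosphino)ferrocenyl]ethyldicyclohexylphosphine (Josiphos, 3 mol%), B2pin2 (1.1 equiv), MeOH (2 equiv), THF, rt; then aq KHF2 (4.5 equiv), MeOH, rt; recrystallise from acetone/Et2O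
Reagents that add atoms: bis(pinacolato)diboron, CC1(C)OB(OC1(C)C)B1OC(C)(C)C(C)(C)O1; potassium hydrogen difluoride, [K+].F.[F-]
Why: Copper-catalysed asymmetric conjugate borylation, in which the chiral ligand-bound Cu–Bpin adds to one face of the enoate β-carbon and MeOH protonates the copper enolate, sets the (S) C–B stereocentre (about 90% ee, raised by recrystallisation), and KHF2 then gives a crystalline, configurationally stable homoenolate equivalent.

Step 4
Reactants: 3 6-iodo-7,4'-di-O-benzylapigenin; 6 potassium (S)-[3-(benzyloxy)-3-oxo-1-phenylpropyl]trifluoroborate (1.5 equiv)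
Product: 8 benzyl (3R)-3-{7-(benzyloxy)-2-[4-(benzyloxy)phenyl]-5-hydroxy-4-oxo-4H-chromen-6-yl}-3-phenylpropanoate, via boronic acid 7 (not isolated)
Conditions: Pd(OAc)2 (10 mol%), XPhos (20 mol%), K2CO3 (4 equiv), CPME/H2O 7:1, 90 °C, Ar
Reagents that add atoms: none
Why: Stereospecific Suzuki–Miyaura coupling of a boron homoenolate joins the cinnamate β-carbon (nucleophilic as C–B) to the electrophilic C–I carbon of 3; slow hydrolysis of 6 feeds boronic acid 7, whose ester carbonyl sits on boron and blocks the closed four-centre pathway, so transmetalation to the XPhos-bound arylpalladium iodide is an open backside SE2 process with inversion ((S)-C–B to (R)-C–C), and the benzylic, carbonyl-chelated alkylpalladium reductively eliminates faster than it loses a β-hydride.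

Step 5
Reactants: 8 benzyl (3R)-3-{7-(benzyloxy)-2-[4-(benzyloxy)phenyl]-5-hydroxy-4-oxo-4H-chromen-6-yl}-3-phenylpropanoate
Product: 9 (3R)-3-[5,7-dihydroxy-2-(4-hydroxyphenyl)-4-oxo-4H-chromen-6-yl]-3-phenylpropanoic acid (target)
Conditions: H2 (1 atm), 10% Pd/C, THF/MeOH 1:1, rt, stopped after uptake of 3 equiv H2
Reagents that add atoms: none
Why: Catalytic hydrogenolysis removes both aryl benzyl ethers and the benzyl ester in one neutral operation that breaks no bond at the diarylmethine stereocentre, does not promote lactonisation, and leaves the flavone C2=C3 bond intact at 1 atm.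

**Compound list**
1 | apigenin | O=c1cc(-c2ccc(O)cc2)oc2cc(O)cc(O)c12 | starting material
2 | 7,4'-di-O-benzylapigenin | O=c1cc(-c2ccc(OCc3ccccc3)cc2)oc2cc(OCc3ccccc3)cc(O)c12 | intermediate
3 | 6-iodo-7,4'-di-O-benzylapigenin | O=c1cc(-c2ccc(OCc3ccccc3)cc2)oc2cc(OCc3ccccc3)c(I)c(O)c12 | intermediate
4 | benzyl (E)-cinnamate | O=C(/C=C/c1ccccc1)OCc1ccccc1 | starting material
5 | benzyl (3S)-3-phenyl-3-(4,4,5,5-tetramethyl-1,3,2-dioxaborolan-2-yl)propanoate (not isolated) | O=C(OCc1ccccc1)C[C@@H](c1ccccc1)B1OC(C)(C)C(C)(C)O1 | intermediate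
6 | potassium (S)-[3-(benzyloxy)-3-oxo-1-phenylpropyl]trifluoroborate | [K+].O=C(OCc1ccccc1)C[C@@H](c1ccccc1)[B-](F)(F)F | intermediate
7 | (S)-[3-(benzyloxy)-3-oxo-1-phenylpropyl]boronic acid (not isolated) | O=C(OCc1ccccc1)C[C@@H](c1ccccc1)B(O)O | intermediate
8 | benzyl (3R)-3-{7-(benzyloxy)-2-[4-(benzyloxy)phenyl]-5-hydroxy-4-oxo-4H-chromen-6-yl}-3-phenylpropanoate | O=C(OCc1ccccc1)C[C@H](c1ccccc1)c1c(OCc2ccccc2)cc2oc(-c3ccc(OCc4ccccc4)cc3)cc(=O)c2c1O | intermediate
9 | (3R)-3-[5,7-dihydroxy-2-(4-hydroxyphenyl)-4-oxo-4H-chromen-6-yl]-3-phenylpropanoic acid | O=C(O)C[C@H](c1ccccc1)c1c(O)cc2oc(-c3ccc(O)cc3)cc(=O)c2c1O | target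

**Totals**
Total step count: 5.
Longest linear sequence: 4 (steps 1, 2, 4 and 5).

**Three steps most likely to fail**

Step 4 is the highest risk.
- A secondary benzylic boron reagent has to reach an electron-rich aryl iodide flanked by two oxygen substituents.
- Likely failure modes are slow transmetalation, protodeboronation, and β-hydride loss back to 4 with reduction of 3 to 2.
- Inversion may also be incomplete, because an ester binds boron less firmly than an amide does.
- Partial saponification of the benzyl ester is harmless, since the acid is debenzylated to the same target.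

The fallback sets out from 3 and comes back at 8. It keeps the homoenolate logic but moves the boron onto the flavone half, so the palladium partner is unhindered bromobenzene. A Heck reaction of 3 with benzyl acrylate (Pd(OAc)2, P(o-tol)3, Et3N, DMF, 100 °C) gives benzyl (E)-3-{7-(benzyloxy)-2-[4-(benzyloxy)phenyl]-5-hydroxy-4-oxo-4H-chromen-6-yl}prop-2-enoate F1. Copper-catalysed asymmetric conjugate borylation as in step 3, with the ligand antipode chosen for (R), gives the (3R)-pinacol boronate F2. KHF2 converts this to the potassium (R)-trifluoroborate F3. Under the step 4 conditions this reacts through its (R)-boronic acid F4 with bromobenzene, again with inversion, to give 8.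

Step 5 is the second risk.
- The flavone C2=C3 bond may be over-reduced to the flavanone.
- Traces of iodide may poison the catalyst.
- The hydroxy acid may lactonise partly on concentration, which makes purification awkward.

The fallback sets out from 8 and comes back at 9. It debenzylates without hydrogen and purifies at the lactone stage. BCl3 with pentamethylbenzene (CH2Cl2, −78 to 0 °C) cleaves all three benzyl groups. The crude hydroxy acid is closed on purpose (cat. TsOH, toluene, 60 °C) onto the free, non-chelated 7-OH. This gives (4R)-5-hydroxy-8-(4-hydroxyphenyl)-4-phenyl-3,4-dihydro-2H,6H-pyrano[3,2-g]chromene-2,6-dione F5, which is chromatographed or crystallised. LiOH (THF/H2O, 0 °C) followed by careful acidification to pH 3–4 in the cold opens the lactone to 9.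

Step 3 is the third risk.
- β-Aryl enoates give only about 90% ee in the borylation.
- Methoxide may transesterify the benzyl ester.
- The benzylic trifluoroborate may protodeboronate during isolation.

The fallback sets out from 4 and comes back at 5. It sets the stereocentre by delivering hydride instead of boron. Ester-directed vinylic C–H borylation of 4 ([Ir(OMe)(cod)]2, AsPh3, B2pin2, octane, 120 °C) replaces the β-hydrogen cis to the ester. This gives benzyl (E)-3-phenyl-3-(4,4,5,5-tetramethyl-1,3,2-dioxaborolan-2-yl)prop-2-enoate F6. Asymmetric copper hydride conjugate reduction (Cu(OAc)2, DTBM-SEGPHOS antipode chosen for (S), PMHS, tBuOH, toluene, 0 °C) then gives 5, which is carried on with KHF2 as in step 3.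

**Further compounds**
F1 | step 4 | benzyl (E)-3-{7-(benzyloxy)-2-[4-(benzyloxy)phenyl]-5-hydroxy-4-oxo-4H-chromen-6-yl}prop-2-enoate | O=C(OCc1ccccc1)/C=C/c1c(OCc2ccccc2)cc2oc(-c3ccc(OCc4ccccc4)cc3)cc(=O)c2c1O
F2 | step 4 | benzyl (3R)-3-{7-(benzyloxy)-2-[4-(benzyloxy)phenyl]-5-hydroxy-4-oxo-4H-chromen-6-yl}-3-(4,4,5,5-tetramethyl-1,3,2-dioxaborolan-2-yl)propanoate | O=C(OCc1ccccc1)C[C@@H](B1OC(C)(C)C(C)(C)O1)c1c(OCc2ccccc2)cc2oc(-c3ccc(OCc4ccccc4)cc3)cc(=O)c2c1O
F3 | step 4 | potassium (R)-{3-(benzyloxy)-1-[7-(benzyloxy)-2-[4-(benzyloxy)phenyl]-5-hydroxy-4-oxo-4H-chromen-6-yl]-3-oxopropyl}trifluoroborate | [K+].O=C(OCc1ccccc1)C[C@@H]([B-](F)(F)F)c1c(OCc2ccccc2)cc2oc(-c3ccc(OCc4ccccc4)cc3)cc(=O)c2c1O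
F4 | step 4 | (R)-{3-(benzyloxy)-1-[7-(benzyloxy)-2-[4-(benzyloxy)phenyl]-5-hydroxy-4-oxo-4H-chromen-6-yl]-3-oxopropyl}boronic acid | O=C(OCc1ccccc1)C[C@@H](B(O)O)c1c(OCc2ccccc2)cc2oc(-c3ccc(OCc4ccccc4)cc3)cc(=O)c2c1O
F5 | step 5 | (4R)-5-hydroxy-8-(4-hydroxyphenyl)-4-phenyl-3,4-dihydro-2H,6H-pyrano[3,2-g]chromene-2,6-dione | O=C1C[C@H](c2ccccc2)c2c(O1)cc1oc(-c3ccc(O)cc3)cc(=O)c1c2O
F6 | step 3 | benzyl (E)-3-phenyl-3-(4,4,5,5-tetramethyl-1,3,2-dioxaborolan-2-yl)prop-2-enoate | O=C(OCc1ccccc1)/C=C(/c1ccccc1)B1OC(C)(C)C(C)(C)O1
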